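The runs of Wednesday, Thursday and Friday are what I have for reckoning Monday's flask.

| flask | G | L | Q | time |
|---|---|---|---|---|
| Thursday's | 0.400 M | 1.20 M | 0.0320 M |  |
| Wednesday's | 0.240 M | 1.04 M | 0.0320 M |  |
| Friday's | 0.800 M | 1.20 M | 0.0320 M |  |
| Monday's | 1.20 M | 1.20 M | 0.0960 M | 40 min |

| run | time / min | [Z] / M |
|---|---|---|
| Thursday's run | 1.6 | 0.017 |
| Thursday's run | 3.6 | 0.041 |
| Thursday's run | 8.0 | 0.082 |
| Thursday's run | 18 | 0.155 |
| Thursday's run | 40 | 0.221 |
| Wednesday's run | 1.6 | 0.017 |
| Wednesday's run | 3.6 | 0.029 |
| Wednesday's run | 8.0 | 0.062 |
| Wednesday's run | 18 | 0.104 |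
| Wednesday's run | 40 | 0.138 |
| Friday's run | 1.6 | 0.026 |
| Friday's run | 3.6 | 0.057 |
| Friday's run | 8.0 | 0.127 |
| Friday's run | 18 | 0.227 |
| Friday's run | 40 | 0.344 |

(standard deviation of a reading: 0.004 M)

1. how the opening rate goes with [L] round the charge of the Thursday's run: the exponent of the rate at two percent of G gone to Z
2. how the opening rate goes with [G] round the charge of the Thursday's run: the exponent of the rate at two percent of G gone to Z (one fixed amount of Z, the same in the runs compared)
3. Z in the Monday's run at 40 min, as a share of the G charged

- Overall: G + L -> Z, with Q as catalyst.
- Constant volume, constant temperature.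
- Bound and free are read together.
- "The second partner" is L.
- An order is taken over about fifteen percent of the charge, up and down.

Thursday's and Friday's runs share [L] and [Q] and differ in [G], so I take the mean rate up to 8.0 min in each, 0.0103 M/min for Thursday's run and 0.0159 M/min for Friday's, and their ratio gives a reading of 0.631 for the order in [G]. Wednesday's run has less G and less L, but an order of one in [L] would shift its rate by 13.3%, while the ratio of its reading to Thursday's at 8.0 min carries a scatter of 8.09%, so this pair of runs does not give me the order in [L], and I take one as a working assumption.

Next I compare rates at one moment. In Friday's run, between 18 min and 40 min, Z climbs at 0.00532 M/min around 29.0 min, with [Z] near 0.285 M. Friday's mean rate up to 8.0 min belongs roughly to the charges less half the Z then read, and scaling it by these orders to the charges less that [Z] asks for 0.0102 M/min, which is faster than the climb. I read the gap as a first-order loss of Z, and dividing by [Z] gives 0.0171 /min.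

That is the weak link, for Z that has disappeared was made from G and L, so the charges must be reduced by that Z as well. The area under Friday's readings up to then, divided by [Z], gives a mean age of 17.9 min, and the loss constant times this age times [Z] adds the lost Z back, so the figure drops to 0.0101 /min. Feeding each figure in again gives 0.0129 /min and then 0.0118 /min, and the middle of these two is what I carry as the leak constant, the fraction of the Z present lost per minute: 0.0123 /min.

For Monday's run, taking the order in [Q] as one, untested in these runs, Friday's mean rate scaled to Monday's charge gives an opening rate of 0.0684 M/min. With G and L falling together, integration gives 75.7% made by 40 min. The middle of that Z is 30.3 min old, so a share 68.9% survives, and I commit to 52.1%.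

The forecast differs from my reckoning, with 0.2, 0.6 and 73%, reading the late fall thus: “This suggests catalyst decay”.

The flask gives 1.0, 0.56 and 53.9%.

    Q + G + L → Z + Q (4.734 /M²/min)
    2 G ⇌ G2, settled at all times (33.70 /M)
    Z → Vo (0.01374 /min)

Monday's yield falls chiefly through the step from Z to Vo: the same run without that step reaches 77.6% instead of 53.9%. My leak constant of 0.0123 /min, acting over the age of 30.3 min and applied to that simulated run, gives 53.5%. At 40 min in Monday's run, the 0.646 M of Z is being lost at 0.00888 M/min.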